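The data come from a simulation with constants of no real substance; noise was put on by code.

The question is which flask ends with the largest share of mono adduct in mono adduct plus double product, and how large each share is.

| flask | substrate | partner | temperature | remark | time |
|---|---|---|---|---|---|
| south-east | 0.10 M | 0.11 M | 25 °C | run made earlier |  |
| west | 0.10 M | 0.17 M | 25 °C | run made earlier |  |
| ochre | 0.10 M (in portions, 3, over 20 min) | 0.110 M | 25 °C | first portion at the start, last at 20 min | 30 min |
| teal | 0.10 M | 0.110 M (fed, over 20 min) |  | the addition at −5 °C, then warmed to 25 °C; the feed brings no volume worth counting | 30 min |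
| amber | 0.10 M | 0.110 M (fed, over 20 min) | 25 °C | all else is in the flask from the start; the feed brings no volume worth counting | 30 min |
| green | 0.10 M | 0.110 M | 25 °C | everything together at the start | 30 min |

| run | time / min | mono adduct / % | double product / % | substrate / % |
|---|---|---|---|---|
| south-east | 2.50 | 13.9 | 7.4 | 66.4 |
| south-east | 6.00 | 13.3 | 19.3 | 52.9 |
| south-east | 12.0 | 6.7 | 31.3 | 46.1 |
| south-east | 20.0 | 4.1 | 38.7 | 42.0 |
| west | 1.50 | 16.6 | 8.3 | 63.2 |
| west | 3.00 | 18.4 | 17.9 | 49.7 |
| west | 5.00 | 15.0 | 30.7 | 40.1 |
| west | 6.00 | 14.1 | 35.4 | 37.1 |

(scatter of a reading: 0.5 percentage points)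

- the flask with the highest share of mono adduct in mono adduct plus double product ("all alike" if they lie within 1.5 percentage points) (ochre / teal / amber / green / all alike)
- share of mono adduct in mono adduct plus double product at the end, ochre
- share of mono adduct in mono adduct plus double product at the end, teal
- share of mono adduct in mono adduct plus double product at the end, amber
- share of mono adduct in mono adduct plus double product at the end, green

- a reading or a percentage of mono adduct counts all its forms, free or not
- the earlier runs do not show what temperature does; that part of a forecast is a guess

In both runs the fall of substrate slows while mono adduct, after its early readings, sinks. That suggests a pre-equilibrium: substrate and partner give mono adduct and take it back. Partner is not read, so a balance must supply it. If each missing percent took one partner, each mono adduct one and each double product two, then partner used is the substrate charge times the sum of the fraction of substrate lost and the fraction of double product. The south-east run at 12.0 min then holds 0.0248 M of partner. The holding quotient, c(mono adduct) divided by c(substrate) times c(partner), is there 5.86 M⁻¹.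

One reading proves little. At 6.00 min the same run gives 5.77 M⁻¹, and the west run, with its larger partner charge, gives 5.30 M⁻¹ at 6.00 min. The south-east reading at 20.0 min gives 7.34 M⁻¹, but it rests on 4.1 % of mono adduct with a scatter of 0.5 percentage points. So I reckon mono adduct at the end of a flask as the quotient times c(substrate) times c(partner), which ties the reckoned end share to the partner left.

Green repeats the south-east charges, so its partner can be extrapolated. By the balance, partner in the south-east run fell with a first-order rate of 0.0779 min⁻¹ in the last interval, and that rate carried on leaves 0.006104 M at 30 min. Substrate is taken at its last reading, which overstates it somewhat. My share for green is 3.17 %.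

Teal, if the cold holds it nearly still, resembles the south-east run at 10.0 min. Interpolated between the readings, that run holds 0.0299 M of partner and 48.4 % of substrate, so my share for teal is 23.0 %. The objection stands: the runs show no temperature, so that figure is a guess. Amber and ochre hold charge back at 25 °C, and I commit to no number for them beyond a place between green and teal.

The forecast names teal, with 11 % for ochre, 22 % for teal, 12 % for amber and 6 % for green, which is above my figure for green. Its ground is that “at equal substrate, more partner leaves more mono, so partner level matters”.

The flasks give teal as the highest: ochre 9.48 %, teal 22.1 %, amber 10.2 %, green 3.86 %.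

    substrate + partner ⇌ mono adduct (K = 4.90 M⁻¹, k = 0.0227 M⁻¹ s⁻¹, Ea = 60.0 kJ mol⁻¹, ΔH = −4.00 kJ mol⁻¹)
    substrate + partner → other mono adduct (k = 0.0156 M⁻¹ s⁻¹, Ea = 57.0 kJ mol⁻¹)
    partner + mono adduct → double product (k = 0.0229 M⁻¹ s⁻¹, Ea = 71.0 kJ mol⁻¹)
    partner + other mono adduct → double product (k = 0.0499 M⁻¹ s⁻¹, Ea = 43.0 kJ mol⁻¹)
    substrate → decomposition product (k = 1.04 × 10⁻⁵ s⁻¹, Ea = 94.0 kJ mol⁻¹)
    crystals ⇌ mono adduct, rate k6*(cs6 - [mono adduct]) while solid is left; crystals form when [mono adduct] > cs6 (solubility = 0.0870 M, k = 0.413 s⁻¹)
    (constants at 25 °C)

In green at 4.52 min, dissolved mono adduct falls back 3.8 times as fast as it goes on, and it is made at 0.239 of the rate at which it is used up. The quotient read from the south-east run, applied to the substrate and partner standing in teal at 30.0 min, gives 7.98 % of mono adduct against 8.23 % in the flask. In the neighbour of green with 0.17 M of substrate it gives 0.617 % against 0.804 %.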